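## Structural features

The target is a germacranolide: a ten-membered carbocycle (C1–C10) fused across C6–C7 to an α-methylene-γ-butyrolactone (lactone oxygen on C6, carbonyl C12, exocyclic C11=C13). The carbocycle carries a ketone at C2 flanked by two allylic methylenes: C1, next to the exocyclic C10=C14 methylene, and C3, next to the trisubstituted C4=C5 alkene. C4 bears an acetoxymethyl group (C15) that is cis to C6 across the alkene (ring carbons C3 and C6 trans; CIP descriptor Z), and C8 bears an acetoxy group. The only stereocentres are the contiguous triad C6 (R), C7 (R), C8 (S). Along the extended C5–C9 chain, O6, the C11 branch and O8 lie on the same side, which in the ring means a trans-fused lactone and a C8 oxygen trans to the C7–C11 bond. Fragile features are the doubly skipped C2 ketone (conjugation under acid or base), the methylene lactone (Michael acceptor), the allylic acetate, and a free C8 hydroxyl that can take the lactone carbonyl from O6. Any C6 or C8 carbonyl intermediate also has an allylic α-hydrogen on C7 and a β-oxygen that can be eliminated. The real difficulty is closing a ten-membered ring that holds four sp2 ring atoms while keeping the alkene geometry, the skipped enone and the triad intact. The key step uses the fact that C6 is an allylic carbinol carbon bonded to C5 of the trisubstituted alkene: the geometry is stored in a C5 iodoalkene, and C5–C6 is made by alkenylation of a C6 aldehyde with an organochromium reagent that ignores the C2 ketone.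

## Logic of the disconnections

30 ⇒ 29 ⇒ 28. The two acyl–oxygen bonds at O8 and O15 are cut and both hydroxyls are re-masked as tert-butyldimethylsilyl ethers. An acetate on O8 would sit β to the C6 carbonyl needed for ring closure and would be eliminated across the acidic C7–H; an allylic acetate at C15 is a liability towards low-valent nickel. The gain is that every C–C bond-forming step sees only robust ethers. The demand is a non-basic desilylation of 28 and prompt acetylation of 29, because the free C8 hydroxyl can attack the lactone.

28 ⇒ 25 ⇒ 24. The lactone O6–C12 bond is cut, C12 is taken down to the primary allylic alcohol and hidden as a triethylsilyl ether. A methylene lactone would not survive the organometallic steps; as a 2-propenyl branch on C7 it is inert. The gain is that the lactone needs no C–C bond of its own. The demand is removal of one silyl group out of three, and an oxidation that takes the primary C12 alcohol before the secondary allylic C6 alcohol and leaves the ketone alone.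

24 ⇒ 21. The C5–C6 bond is cut between the alkene carbon and the carbinol carbon. This is the only ring bond whose formation makes the ring, fixes nothing new on the alkene and creates the C6 oxygen in the right place. The gain is an open chain with two stereocentres and a geometrically defined iodoalkene. The demand is addition to the aldehyde and not the C2 ketone, retention of alkene geometry, Re-face attack at C6, and cyclisation faster than intermolecular coupling.

21 ⇒ 20 ⇒ 19 ⇒ 18 + 7. The C2 ketone and C6 aldehyde are traced to the C2/C6 diol 20 and its C6 acetate 19, so that the sensitive keto aldehyde exists for one step only. Then C1–C2 is cut: a homoallylic carbinol next to the C10 methylene is the retron of an allylsilane addition. The gain is a convergent split into two pieces of similar size, with the C2 configuration irrelevant. The demand is a Lewis-acid step that spares the silyl ethers and the β,γ-unsaturated aldehyde, and an acetate removal that does not move the C8 silyl group to O6.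

18 ⇒ 17 ⇒ 14 + 15. C8–C9 is cut, again a homoallylic alcohol retron. 15 supplies C9, C10 and the two remaining methylene carbons with two allyl termini of different reactivity. The gain is that one four-carbon unit links both halves. The demand is reagent control at C8, since the bias of C7 is unreliable, and activation of the chloride terminus without touching the silane terminus.

14 ⇒ 13 ⇒ 12 ⇒ 11 ⇒ 9 + 10, and 9 ⇒ 8. C7 sits on a prochiral 2-substituted propane-1,3-diol, so both arms are taken back to the ester level and the C7–C11 bond is cut between the malonate carbon and the alkenyl bromide. The gain is that C7 comes from differentiation of enantiotopic groups without a chiral reagent, and C12 is already oxygenated. The demand is an alkenylation that leaves the double bond out of conjugation and an enzyme that acylates the arm destined to be C6.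

7 ⇒ 5 ⇒ 4 ⇒ 1 + 2. The C2 aldehyde is traced to the terminal alkene of an allyl group; C3–C4 and the C5–iodine bond are then cut on the alkyne. The gain is that one anti-carbometalation sets the whole trisubstituted alkene from a three-carbon alkynol. The demand is regio- and stereocontrol in the carbomagnesiation and an oxidative cleavage that takes only the terminal alkene.

## Other disconnections considered

Alternative 1: The cut is the C4=C5 double bond itself. O6 and O15 are tied as a diisopropylsilylene acetal in the acyclic diene A2, and ring-closing metathesis between the C5 vinyl group and the C4 methylene (second-generation Grubbs catalyst, toluene, 40–80 °C) would give the seven-membered dioxasilepine A1.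
- In favour: the small ring allows only the arrangement with C15 cis to C6; the step creates no stereocentre and needs no chiral ligand; ruthenium carbenes tolerate silyl ethers, acetates and the chloride; the C9 allyl chloride of A1 is already set up for a later chromium-mediated closure of C8–C9.
- Against: the metathesis does not close the carbocycle, so an equally demanding ten-membered closure (C8–C9, with C8 to be controlled inside the ring) still follows. The C6 centre has to be made earlier by vinyl addition to a C6 aldehyde, with the same weak bias from C7. The catalyst must choose the C4 methylene over two other 1,1-disubstituted alkenes (C10=C14, C11=C13). The tether and the C2 dithiane cost extra operations, and the dithiane must come off late beside the skipped diene.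
- Comparison: on security of the alkene geometry the alternative is the equal of the chosen plan (ring enforcement against chelate-controlled anti-carbomagnesiation), and on functional-group tolerance of the key step it is the better one. The chosen plan is ahead on structure, because its key step makes the ring, C5–C6 and C6 in one operation and carries C2 unmasked. In step count the alternative should be longer by the tether, the dithiane and the second ring closure.

Alternative 2: The cut is C2–C3, made while a temporary C5–C10 bond is broken. The potassium alkoxide of the 1-vinyl-2-alkenylcyclohexanol A4 (KH, 18-crown-6, THF) would undergo the anionic oxy-Cope [3,3] shift through a chair transition state and give, after protonation of the enolate, the cyclodec-5-enone A3.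
- In favour: the triad C6–C8 is assembled on a chair cyclohexane with all three substituents equatorial; ring expansion needs no high dilution; enolate formation makes the shift irreversible. On these three points the alternative is better than the chosen plan.
- Against: the oxidation pattern of A3 does not match the target. C2 arrives as an unactivated methylene, the carbonyl sits at C10 where a methylene is needed, and the lactone lacks C13, so a C–H oxidation at C2, a methylenation of an enolisable ketone and a lactone α-methylenation would all follow. KH next to a lactone with acidic C11 hydrogens and a β-silyloxy group invites enolate chemistry and acyl transfer to the tertiary alkoxide.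
- Comparison: a concerted pericyclic step is mechanistically cleaner, and A4 is the safer vehicle for the stereocentres. The chosen plan, however, has every oxygen in its final position at ring closure, and the repair of C2, C10 and C13 should make the alternative clearly longer.

Alternative 3: The cut is C8–C9, with an O–C14 ether link in its place in the eleven-membered α-stannyl allyl ether A6. Tin–lithium exchange at C8 (n-BuLi, THF, −78 °C) would trigger the Wittig–Still [2,3] shift, forming C8–C9, breaking O–C14 and giving the ten-membered carbocycle A5 with the free C8 hydroxyl and the C10=C14 methylene.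
- In favour: strain is introduced by contracting an easier eleven-membered ether; the shift is concerted and stereospecific (exchange with retention, shift with inversion at C8); methylene and hydroxyl appear in one step. On stereochemical definition of the ring-forming step the alternative is the better one, and on tolerance of silyl ethers at low temperature it is equal.
- Against: the problems move into the making of A6, namely a macro-etherification and a diastereoselective stannylation next to C7 with the same ambiguous bias. The C8 carbanion has a silyloxy group on C6 in a 1,4-relationship, so oxygen-to-carbon silyl migration and the [1,2] shift compete. The C2 ketone must travel as a dithiane.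
- Comparison: the chosen plan closes the ring by a polar addition that tolerates the free C2 ketone and sets C6 by a ligand, whereas here C6, C7 and C8 must all be in place before the ring contracts. The alternative should be longer by the ether macrocyclisation, the stannane and the dithiane operations.

Key step: step 14

Assumption: in step 7 the lipase is taken to acylate the pro-R hydroxymethyl arm of 12; lipases of the opposite enantiotopic preference exist, so only the choice of enzyme depends on this.

Remark: 21, 24 and 30 have the same spatial arrangement at C6–C8; the descriptor of C7 changes (R in 21, S in 24, 25 and 28, R in 29 and 30) only because the CIP ranking of its neighbours changes.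

Abbreviations: TBS = tert-butyldimethylsilyl, TES = triethylsilyl.

## Steps

Step 1
Reactants: 1 prop-2-yn-1-ol; 2 allylmagnesium bromide
Product: 4 (2Z)-2-(iodomethylidene)pent-4-en-1-ol, via cyclic alkenylmagnesium alkoxide 3 (not isolated)
Conditions: 2 (2.5 equiv), CuI (10 mol%), Et2O, −10 °C to rt; then iodine, THF, −40 to 0 °C; aq. NH4Cl
Reagents that add atoms: iodine, [I][I]
Why: Copper-catalysed anti-carbomagnesiation of the magnesium alkoxide of 1 puts the allyl group on the internal alkyne carbon and magnesium on the terminal carbon, held cis to the CH2O group in chelate 3; iodinolysis of the C–Mg bond with retention should give the iodoalkene with iodine cis to CH2OH.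

Step 2
Reactants: 4 (2Z)-2-(iodomethylidene)pent-4-en-1-ol
Product: 5 tert-butyl{[(2Z)-2-(iodomethylidene)pent-4-en-1-yl]oxy}dimethylsilane
Conditions: TBSCl, imidazole, CH2Cl2, 0 °C to rt
Reagents that add atoms: tert-butyldimethylsilyl chloride, CC(C)(C)[Si](C)(C)Cl
Why: Standard silylation of a primary allylic alcohol; the TBS ether will later serve as the C15 oxygen mask through all C–C bond formations.

Step 3
Reactants: 5 tert-butyl{[(2Z)-2-(iodomethylidene)pent-4-en-1-yl]oxy}dimethylsilane
Product: 7 (3Z)-3-[(TBSO)methyl]-4-iodobut-3-enal, via diol 6 (not isolated)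
Conditions: OsO4 (2 mol%), NaIO4 (4 equiv), 2,6-lutidine, dioxane/H2O, rt
Reagents that add atoms: osmium tetroxide, O=[Os](=O)(=O)=O; sodium periodate, [Na+].[O-]I(=O)(=O)=O
Why: Lemieux–Johnson cleavage: OsO4 should dihydroxylate the unhindered, electron-richer terminal vinyl group in preference to the iodine-bearing trisubstituted alkene, and NaIO4 cleaves diol 6 and reoxidises osmium. The β,γ-unsaturated aldehyde is used without storage.

Step 4
Reactants: 8 2-bromoprop-2-en-1-ol
Product: 9 [(2-bromoprop-2-en-1-yl)oxy]triethylsilane
Conditions: TESCl, imidazole, CH2Cl2, 0 °C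
Reagents that add atoms: triethylsilyl chloride, CC[Si](CC)(CC)Cl
Why: Standard silylation; the TES ether marks the future C12 oxygen as the one silyl group that can later be removed beside two TBS ethers.

Step 5
Reactants: 9 [(2-bromoprop-2-en-1-yl)oxy]triethylsilane; 10 diethyl malonate
Product: 11 diethyl 2-[3-(TESO)prop-1-en-2-yl]propanedioate
Conditions: CuI (10 mol%), L-proline (20 mol%), Cs2CO3, DMSO, 45 °C; cold aq. NH4Cl
Reagents that add atoms: none
Why: Copper-catalysed Ullmann–Hurtley-type C-alkenylation of a malonate with an alkenyl bromide forms the C7–C11 bond; a cold, weakly acidic quench should protonate at the α-carbon so that the alkene stays out of conjugation.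

Step 6
Reactants: 11 diethyl 2-[3-(TESO)prop-1-en-2-yl]propanedioate
Product: 12 2-[3-(TESO)prop-1-en-2-yl]propane-1,3-diol
Conditions: LiAlH4, Et2O, −20 to 0 °C (ester added to the hydride)
Reagents that add atoms: none
Why: Hydride reduction of both esters to the prochiral 1,3-diol; low temperature and inverse addition limit enolisation of the acidic malonate C–H.

Step 7
Reactants: 12 2-[3-(TESO)prop-1-en-2-yl]propane-1,3-diol
Product: 13 (2R)-3-hydroxy-2-[3-(TESO)prop-1-en-2-yl]propyl acetate
Conditions: Burkholderia cepacia lipase (immobilised), vinyl acetate, i-Pr2O, rt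
Reagents that add atoms: vinyl acetate, C=COC(C)=O
Why: Lipase-catalysed desymmetrisation of a prochiral 2-substituted propane-1,3-diol by irreversible transesterification sets C7. Acetylation of the pro-R arm gives the (R)-monoacetate, whose acetylated arm becomes C6 and whose free arm becomes C8.

Step 8
Reactants: 13 (2R)-3-hydroxy-2-[3-(TESO)prop-1-en-2-yl]propyl acetate
Product: 14 (2S)-3-oxo-2-[3-(TESO)prop-1-en-2-yl]propyl acetate
Conditions: Dess–Martin periodinane, NaHCO3, CH2Cl2, 0 °C
Reagents that add atoms: none
Why: Buffered Dess–Martin oxidation, done promptly so that acyl migration in 13 cannot erode the enantiomeric purity; the neutral medium avoids epimerisation at C7 and β-elimination of acetate, and 14 is used crude.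

Step 9
Reactants: 14 (2S)-3-oxo-2-[3-(TESO)prop-1-en-2-yl]propyl acetate; 15 2-(chloromethyl)-3-(trimethylsilyl)prop-1-ene
Product: 17 (2S,3S)-3-hydroxy-2-[3-(TESO)prop-1-en-2-yl]-5-[(trimethylsilyl)methyl]hex-5-en-1-yl acetate, via allylchromium dichloride 16 (not isolated)
Conditions: CrCl2 (10 mol%), N-[2-(4-isopropyl-4,5-dihydrooxazol-2-yl)-6-methylphenyl]methanesulfonamide (one antipode, 11 mol%), proton sponge (11 mol%), Mn powder, Cp2ZrCl2, LiCl, MeCN, rt
Reagents that add atoms: none
Why: Chromium-catalysed asymmetric Nozaki–Hiyama allylation: the chloride terminus of 15 is reduced to allylchromium 16, which adds through a six-membered chair transition state while the allylsilane terminus stays inert. The antipode of the oxazoline sulfonamide that delivers the allyl group to the Si face of the C8 aldehyde should set C8 as S, overriding the weak bias of C7.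

Step 10
Reactants: 17 (2S,3S)-3-hydroxy-2-[3-(TESO)prop-1-en-2-yl]-5-[(trimethylsilyl)methyl]hex-5-en-1-yl acetate
Product: 18 (2S,3S)-3-(TBSO)-2-[3-(TESO)prop-1-en-2-yl]-5-[(trimethylsilyl)methyl]hex-5-en-1-yl acetate
Conditions: TBSOTf, 2,6-lutidine, CH2Cl2, −78 °C
Reagents that add atoms: tert-butyldimethylsilyl triflate, CC(C)(C)[Si](C)(C)OS(=O)(=O)C(F)(F)F
Why: Silylation of the hindered secondary C8 alcohol with the silyl triflate; the lutidine buffer prevents protodesilylation of the allylsilane.

Step 11
Reactants: 18 (2S,3S)-3-(TBSO)-2-[3-(TESO)prop-1-en-2-yl]-5-[(trimethylsilyl)methyl]hex-5-en-1-yl acetate; 7 (3Z)-3-[(TBSO)methyl]-4-iodobut-3-enal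
Product: 19 (2S,3S,9Z)-3-(TBSO)-9-[(TBSO)methyl]-7-hydroxy-10-iodo-5-methylidene-2-[3-(TESO)prop-1-en-2-yl]dec-9-en-1-yl acetate (both epimers at the carbinol, ring carbon C2)
Conditions: BF3·OEt2, CH2Cl2, −78 °C; aq. NaHCO3 at −78 °C
Reagents that add atoms: none
Why: Hosomi–Sakurai allylation: the alkene terminus of the allylsilane attacks the BF3-activated aldehyde to form C1–C2, and loss of the silyl group from the β-silyl cation leaves the C10=C14 methylene. The allylsilane is far more nucleophilic than the 1,1-disubstituted alkene of the C11 branch, and the C2 configuration is irrelevant because C2 is oxidised later.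

Step 12
Reactants: 19 (2S,3S,9Z)-3-(TBSO)-9-[(TBSO)methyl]-7-hydroxy-10-iodo-5-methylidene-2-[3-(TESO)prop-1-en-2-yl]dec-9-en-1-yl acetate
Product: 20 (2S,3S,9Z)-3-(TBSO)-9-[(TBSO)methyl]-10-iodo-5-methylidene-2-[3-(TESO)prop-1-en-2-yl]dec-9-ene-1,7-diol (both C7 epimers)
Conditions: i-Bu2AlH, CH2Cl2, −78 °C; aq. Rochelle salt
Reagents that add atoms: none
Why: Reductive removal of the primary acetate at low temperature; chosen over basic methanolysis to exclude 1,3-migration of the C8 silyl group to the C6 oxygen and loss of the TES ether.

Step 13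
Reactants: 20 (2S,3S,9Z)-3-(TBSO)-9-[(TBSO)methyl]-10-iodo-5-methylidene-2-[3-(TESO)prop-1-en-2-yl]dec-9-ene-1,7-diol
Product: 21 (2R,3S,9Z)-3-(TBSO)-9-[(TBSO)methyl]-10-iodo-5-methylidene-7-oxo-2-[3-(TESO)prop-1-en-2-yl]dec-9-enal
Conditions: Dess–Martin periodinane (3 equiv), NaHCO3, CH2Cl2, 0 °C; rapid filtration, used at once
Reagents that add atoms: none
Why: Double Dess–Martin oxidation of the C2 and C6 alcohols under buffered neutral conditions, so that the skipped C2 ketone is not conjugated and the C7 centre of the aldehyde is not epimerised; the C2 epimers converge.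

Step 14
Reactants: 21 (2R,3S,9Z)-3-(TBSO)-9-[(TBSO)methyl]-10-iodo-5-methylidene-7-oxo-2-[3-(TESO)prop-1-en-2-yl]dec-9-enal
Product: 24 (3Z,5R,6S,7S)-7-(TBSO)-3-[(TBSO)methyl]-5-hydroxy-9-methylidene-6-[3-(TESO)prop-1-en-2-yl]cyclodec-3-en-1-one, via alkenylchromium dichloride 22 (not isolated), via zirconocene alkoxide 23 (not isolated)
Conditions: CrCl3 (20 mol%), NiCl2(dme) (3 mol%), N-[2-(4-isopropyl-4,5-dihydrooxazol-2-yl)-6-methylphenyl]methanesulfonamide (one antipode, 24 mol%), proton sponge (24 mol%), Cp2ZrCl2 (1.5 equiv), LiCl, MeCN/DMF, undivided cell, Al anode, Ni-foam cathode, constant current, rt, 21 added slowly (final 2 mM); aq. work-up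
Reagents that add atoms: none
Why: At the cathode CrCl3 is reduced to divalent chromium and NiCl2 to zerovalent nickel; nickel inserts into the C5–iodine bond of 21 with retention of the alkene geometry and passes the alkenyl group to chromium, giving 22. The alkenyl trivalent chromium centre adds to the C6 aldehyde, Cp2ZrCl2 takes over the alkoxide as 23 so that chromium returns to the cathode, and aqueous work-up frees alcohol 24. The closest known reaction type is the nickel/chromium Nozaki–Hiyama–Kishi macrocyclisation of iodoalkene aldehydes, run here with the cathodic chromium turnover known for the intermolecular coupling. The ten-membered ring closes in the 10-exo-trig mode, the carbonyl oxygen staying outside the ring. The new C6 centre is controlled by the chiral oxazoline sulfonamide on chromium, used as the antipode that steers the alkenyl group to the Re face of the aldehyde (C6 R, H6 and H7 trans as the trans lactone requires), because C7 alone gives no reliable bias. Selectivity for the aldehyde over the C2 ketone rests on the known preference of alkenylchromium reagents and on the fact that attack at C2 would need a four-membered ring; the neutral medium spares the skipped enone, the silyl ethers and the C7–H. Slow addition keeps the stationary concentration of 21 low so that ring closure outruns dimerisation, helped by the sp2 centres at C2, C4, C5 and C10, which cut the rotational freedom of the chain.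

Step 15
Reactants: 24 (3Z,5R,6S,7S)-7-(TBSO)-3-[(TBSO)methyl]-5-hydroxy-9-methylidene-6-[3-(TESO)prop-1-en-2-yl]cyclodec-3-en-1-one
Product: 25 (3Z,5R,6S,7S)-7-(TBSO)-3-[(TBSO)methyl]-5-hydroxy-6-(3-hydroxyprop-1-en-2-yl)-9-methylidenecyclodec-3-en-1-one
Conditions: PPTS (cat.), MeOH/CH2Cl2, 0 °C
Reagents that add atoms: none
Why: Acid-catalysed methanolysis should remove the primary TES ether much faster than the bulkier TBS ethers, freeing only the C12 hydroxyl.

Step 16
Reactants: 25 (3Z,5R,6S,7S)-7-(TBSO)-3-[(TBSO)methyl]-5-hydroxy-6-(3-hydroxyprop-1-en-2-yl)-9-methylidenecyclodec-3-en-1-one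
Product: 28 (3aS,4S,10Z,11aR)-4-(TBSO)-10-[(TBSO)methyl]-3,6-dimethylidene-3a,4,5,6,7,9-hexahydrocyclodeca[b]furan-2,8(3H,11aH)-dione, via hydroxy enal 26 (not isolated), via lactol 27 (not isolated)
Conditions: TEMPO (20 mol%), PhI(OAc)2 (2.5 equiv), CH2Cl2, rt
Reagents that add atoms: none
Why: Oxoammonium-mediated oxidative lactonisation of a 1,4-diol: the primary allylic C12 alcohol is oxidised before the secondary C6 alcohol, enal 26 is trapped by the C6 hydroxyl as lactol 27, and a second oxidation gives the α-methylene-γ-lactone. C6 and C7 are untouched, so the lactone is trans-fused.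

Step 17
Reactants: 28 (3aS,4S,10Z,11aR)-4-(TBSO)-10-[(TBSO)methyl]-3,6-dimethylidene-3a,4,5,6,7,9-hexahydrocyclodeca[b]furan-2,8(3H,11aH)-dione
Product: 29 (3aR,4S,10Z,11aR)-4-hydroxy-10-(hydroxymethyl)-3,6-dimethylidene-3a,4,5,6,7,9-hexahydrocyclodeca[b]furan-2,8(3H,11aH)-dione
Conditions: HF·pyridine, pyridine, THF, 0 °C to rt
Reagents that add atoms: none
Why: Fluoride cleavage of both TBS ethers under buffered, weakly acidic conditions, which avoid base-induced conjugation of the skipped enone, Michael addition to the methylene lactone and transfer of the lactone to O8.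

Step 18
Reactants: 29 (3aR,4S,10Z,11aR)-4-hydroxy-10-(hydroxymethyl)-3,6-dimethylidene-3a,4,5,6,7,9-hexahydrocyclodeca[b]furan-2,8(3H,11aH)-dione
Product: 30 [(3aR,4S,10Z,11aR)-4-(acetyloxy)-3,6-dimethylidene-2,8-dioxo-2,3,3a,4,5,6,7,8,9,11a-decahydrocyclodeca[b]furan-10-yl]methyl acetate
Conditions: Ac2O, pyridine, DMAP (cat.), CH2Cl2, 0 °C
Reagents that add atoms: acetic anhydride, CC(=O)OC(C)=O
Why: Standard acylation of the primary allylic and the secondary hydroxyl; run cold and directly after step 17 so that the free C8 hydroxyl has no time to attack the lactone.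

## Compound list

1 | prop-2-yn-1-ol | C#CCO | starting material
2 | allylmagnesium bromide | C=CC[Mg]Br | starting material
3 | cyclic alkenylmagnesium alkoxide (4-allyl-2,5-dihydro-1,2-oxamagnesole) | C=CCC1=C[Mg]OC1 | intermediate
4 | (2Z)-2-(iodomethylidene)pent-4-en-1-ol | I/C=C(CO)/CC=C | intermediate
5 | tert-butyl{[(2Z)-2-(iodomethylidene)pent-4-en-1-yl]oxy}dimethylsilane | I/C=C(CO[Si](C)(C)C(C)(C)C)/CC=C | intermediate
6 | (4Z)-4-[(TBSO)methyl]-5-iodopent-4-ene-1,2-diol (racemic) | I/C=C(CO[Si](C)(C)C(C)(C)C)/CC(O)CO | intermediate
7 | (3Z)-3-[(TBSO)methyl]-4-iodobut-3-enal | I/C=C(CO[Si](C)(C)C(C)(C)C)/CC=O | intermediate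
8 | 2-bromoprop-2-en-1-ol | C=C(Br)CO | starting material
9 | [(2-bromoprop-2-en-1-yl)oxy]triethylsilane | C=C(Br)CO[Si](CC)(CC)CC | intermediate
10 | diethyl malonate | CCOC(=O)CC(=O)OCC | starting material
11 | diethyl 2-[3-(TESO)prop-1-en-2-yl]propanedioate | CCOC(=O)C(C(=C)CO[Si](CC)(CC)CC)C(=O)OCC | intermediate
12 | 2-[3-(TESO)prop-1-en-2-yl]propane-1,3-diol | OCC(CO)C(=C)CO[Si](CC)(CC)CC | intermediate
13 | (2R)-3-hydroxy-2-[3-(TESO)prop-1-en-2-yl]propyl acetate | CC(=O)OC[C@@H](CO)C(=C)CO[Si](CC)(CC)CC | intermediate
14 | (2S)-3-oxo-2-[3-(TESO)prop-1-en-2-yl]propyl acetate | CC(=O)OC[C@@H](C=O)C(=C)CO[Si](CC)(CC)CC | intermediate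
15 | 2-(chloromethyl)-3-(trimethylsilyl)prop-1-ene | C=C(CCl)C[Si](C)(C)C | starting material
16 | {2-[(trimethylsilyl)methyl]prop-2-en-1-yl}chromium dichloride (trivalent chromium, chiral ligand not drawn) | C=C(C[Cr](Cl)Cl)C[Si](C)(C)C | intermediate
17 | (2S,3S)-3-hydroxy-2-[3-(TESO)prop-1-en-2-yl]-5-[(trimethylsilyl)methyl]hex-5-en-1-yl acetate | CC(=O)OC[C@H](C(=C)CO[Si](CC)(CC)CC)[C@@H](O)CC(=C)C[Si](C)(C)C | intermediate
18 | (2S,3S)-3-(TBSO)-2-[3-(TESO)prop-1-en-2-yl]-5-[(trimethylsilyl)methyl]hex-5-en-1-yl acetate | CC(=O)OC[C@H](C(=C)CO[Si](CC)(CC)CC)[C@@H](O[Si](C)(C)C(C)(C)C)CC(=C)C[Si](C)(C)C | intermediate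
19 | (2S,3S,9Z)-3-(TBSO)-9-[(TBSO)methyl]-7-hydroxy-10-iodo-5-methylidene-2-[3-(TESO)prop-1-en-2-yl]dec-9-en-1-yl acetate (both C7 epimers) | I/C=C(CO[Si](C)(C)C(C)(C)C)/CC(O)CC(=C)C[C@H](O[Si](C)(C)C(C)(C)C)[C@@H](C(=C)CO[Si](CC)(CC)CC)COC(C)=O | intermediate
20 | (2S,3S,9Z)-3-(TBSO)-9-[(TBSO)methyl]-10-iodo-5-methylidene-2-[3-(TESO)prop-1-en-2-yl]dec-9-ene-1,7-diol (both C7 epimers) | I/C=C(CO[Si](C)(C)C(C)(C)C)/CC(O)CC(=C)C[C@H](O[Si](C)(C)C(C)(C)C)[C@@H](C(=C)CO[Si](CC)(CC)CC)CO | intermediate
21 | (2R,3S,9Z)-3-(TBSO)-9-[(TBSO)methyl]-10-iodo-5-methylidene-7-oxo-2-[3-(TESO)prop-1-en-2-yl]dec-9-enal | I/C=C(CO[Si](C)(C)C(C)(C)C)/CC(=O)CC(=C)C[C@H](O[Si](C)(C)C(C)(C)C)[C@@H](C(=C)CO[Si](CC)(CC)CC)C=O | intermediate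
22 | alkenylchromium dichloride from 21 (iodine replaced by trivalent chromium, same geometry and configuration, ligand not drawn) | Cl[Cr](Cl)/C=C(CO[Si](C)(C)C(C)(C)C)/CC(=O)CC(=C)C[C@H](O[Si](C)(C)C(C)(C)C)[C@@H](C(=C)CO[Si](CC)(CC)CC)C=O | intermediate
23 | zirconocene chloride alkoxide of 24 (O–Zr on C6) | C=C1CC(=O)C/C(CO[Si](C)(C)C(C)(C)C)=C/[C@@H](O[Zr](Cl)(C2C=CC=C2)C2C=CC=C2)[C@H](C(=C)CO[Si](CC)(CC)CC)[C@@H](O[Si](C)(C)C(C)(C)C)C1 | intermediate
24 | (3Z,5R,6S,7S)-7-(TBSO)-3-[(TBSO)methyl]-5-hydroxy-9-methylidene-6-[3-(TESO)prop-1-en-2-yl]cyclodec-3-en-1-one | C=C1CC(=O)C/C(CO[Si](C)(C)C(C)(C)C)=C/[C@@H](O)[C@H](C(=C)CO[Si](CC)(CC)CC)[C@@H](O[Si](C)(C)C(C)(C)C)C1 | intermediate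
25 | (3Z,5R,6S,7S)-7-(TBSO)-3-[(TBSO)methyl]-5-hydroxy-6-(3-hydroxyprop-1-en-2-yl)-9-methylidenecyclodec-3-en-1-one | C=C1CC(=O)C/C(CO[Si](C)(C)C(C)(C)C)=C/[C@@H](O)[C@H](C(=C)CO)[C@@H](O[Si](C)(C)C(C)(C)C)C1 | intermediate
26 | hydroxy enal: 25 with C12 oxidised to the aldehyde (2-substituted propenal, configuration unchanged) | C=C1CC(=O)C/C(CO[Si](C)(C)C(C)(C)C)=C/[C@@H](O)[C@H](C(=C)C=O)[C@@H](O[Si](C)(C)C(C)(C)C)C1 | intermediate
27 | lactol: trans-fused 2-hydroxy-3-methylidenetetrahydrofuran from 26 (both anomers) | C=C1CC(=O)C/C(CO[Si](C)(C)C(C)(C)C)=C/[C@H]2OC(O)C(=C)[C@@H]2[C@@H](O[Si](C)(C)C(C)(C)C)C1 | intermediate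
28 | (3aS,4S,10Z,11aR)-4-(TBSO)-10-[(TBSO)methyl]-3,6-dimethylidene-3a,4,5,6,7,9-hexahydrocyclodeca[b]furan-2,8(3H,11aH)-dione | C=C1CC(=O)C/C(CO[Si](C)(C)C(C)(C)C)=C/[C@H]2OC(=O)C(=C)[C@@H]2[C@@H](O[Si](C)(C)C(C)(C)C)C1 | intermediate
29 | (3aR,4S,10Z,11aR)-4-hydroxy-10-(hydroxymethyl)-3,6-dimethylidene-3a,4,5,6,7,9-hexahydrocyclodeca[b]furan-2,8(3H,11aH)-dione | C=C1CC(=O)C/C(CO)=C/[C@H]2OC(=O)C(=C)[C@@H]2[C@@H](O)C1 | intermediate
30 | [(3aR,4S,10Z,11aR)-4-(acetyloxy)-3,6-dimethylidene-2,8-dioxo-2,3,3a,4,5,6,7,8,9,11a-decahydrocyclodeca[b]furan-10-yl]methyl acetate | C=C1CC(=O)C/C(COC(C)=O)=C/[C@H]2OC(=O)C(=C)[C@@H]2[C@@H](OC(C)=O)C1 | target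

## Step count and least certain steps

Total: 18 steps. Longest linear sequence: 15 steps (8 to 30, steps 4–18); the branch from 1 joins at step 11 after 3 steps.

Step 14 (key step).
- Most likely failure: poor facial selectivity at C6, because the conformation of the closing ten-membered ring may override the ligand. Intermolecular coupling or cathodic reduction of the carbon–iodine bond before cyclisation may also compete.
- Fallback (sets out from 21, returns at 24): an oxidation–reduction correction is not used, since a C6 enone would have to be reduced beside the C2 ketone. Instead the C6 epimer is inverted. If closure of 21 under the same nickel/chromium conditions prefers the Si face, it should give the (3Z,5S,6S,7S)-alcohol F1. Mitsunobu reaction of F1 with chloroacetic acid, PPh3 and diisopropyl azodicarboxylate should give the inverted chloroacetate F2. Thiourea with NaHCO3 in methanol then removes the chloroacetyl group under near-neutral conditions to give 24.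

Step 9.
- Most likely failure: insufficient reagent control in a mismatched pairing with the C7 centre, so that the C8 epimer forms alongside; β-elimination of acetic acid from 14 if the addition is slow.
- Fallback (sets out from 15 and 14, returns at 17): 15 is treated with Bu3SnLi to give tributyl{2-[(trimethylsilyl)methyl]prop-2-en-1-yl}stannane F3. Aldehyde 14 is then allylated with F3 under Ti(OiPr)4/BINOL catalysis (Keck asymmetric allylation, open transition state, BINOL antipode chosen for Si-face attack) to give 17. The stannane terminus reacts in preference to the silane terminus.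

Step 5.
- Most likely failure: isomerisation of 11 into the conjugated alkylidene malonate during coupling or work-up, low reactivity of the 1,1-disubstituted alkenyl bromide, or loss of the TES group in basic DMSO.
- Fallback (sets out from 9, returns at 12): palladium-catalysed coupling of 9 with the Reformatsky reagent BrZnCH2CO2t-Bu (Pd2(dba)3, P(t-Bu)3, THF) should give tert-butyl 3-[(TESO)methyl]but-3-enoate F4. Deprotonation with LDA at −78 °C and α-hydroxymethylation with monomeric formaldehyde gives tert-butyl 2-(hydroxymethyl)-3-[(TESO)methyl]but-3-enoate F5. LiAlH4 reduction gives 12.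

Step 11.
- Most likely failure: Lewis-acid damage before the C–C bond forms, that is loss of the primary TES ether of 18, protodesilylation of the allylsilane, or isomerisation of 7.
- Fallback (sets out from 7, 15 and 14, returns at 20): the Lewis-acid step is moved to the small fragments and the union is done by neutral chromium chemistry. 7 and 15 with BF3·OEt2 should give the chloro alcohol F6, which is acetylated to the chloro acetate F7. Aldehyde 14 is allylated with F7 under the chromium conditions of step 9 (no nickel, so the iodoalkene stays intact) to give the C8 alcohol F8. TBSOTf and 2,6-lutidine give the silyl ether F9, and i-Bu2AlH removes both acetates to give 20.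

## Further compounds

F1 | step 14 | (3Z,5S,6S,7S)-7-(TBSO)-3-[(TBSO)methyl]-5-hydroxy-9-methylidene-6-[3-(TESO)prop-1-en-2-yl]cyclodec-3-en-1-one (C6 epimer of 24) | C=C1CC(=O)C/C(CO[Si](C)(C)C(C)(C)C)=C/[C@H](O)[C@H](C(=C)CO[Si](CC)(CC)CC)[C@@H](O[Si](C)(C)C(C)(C)C)C1
F2 | step 14 | chloroacetate of 24 (C6 configuration of 24) | C=C1CC(=O)C/C(CO[Si](C)(C)C(C)(C)C)=C/[C@@H](OC(=O)CCl)[C@H](C(=C)CO[Si](CC)(CC)CC)[C@@H](O[Si](C)(C)C(C)(C)C)C1
F3 | step 9 | tributyl{2-[(trimethylsilyl)methyl]prop-2-en-1-yl}stannane | C=C(C[Sn](CCCC)(CCCC)CCCC)C[Si](C)(C)C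
F4 | step 5 | tert-butyl 3-[(TESO)methyl]but-3-enoate | CC(C)(C)OC(=O)CC(=C)CO[Si](CC)(CC)CC
F5 | step 5 | tert-butyl 2-(hydroxymethyl)-3-[(TESO)methyl]but-3-enoate (racemic) | CC(C)(C)OC(=O)C(CO)C(=C)CO[Si](CC)(CC)CC
F6 | step 11 | (6Z)-6-[(TBSO)methyl]-2-(chloromethyl)-7-iodohepta-1,6-dien-4-ol (racemic) | I/C=C(CO[Si](C)(C)C(C)(C)C)/CC(O)CC(=C)CCl
F7 | step 11 | (6Z)-6-[(TBSO)methyl]-2-(chloromethyl)-7-iodohepta-1,6-dien-4-yl acetate (racemic) | I/C=C(CO[Si](C)(C)C(C)(C)C)/CC(OC(C)=O)CC(=C)CCl
F8 | step 11 | (2S,3S,9Z)-9-[(TBSO)methyl]-3-hydroxy-10-iodo-5-methylidene-2-[3-(TESO)prop-1-en-2-yl]dec-9-ene-1,7-diyl diacetate (both C7 epimers) | I/C=C(CO[Si](C)(C)C(C)(C)C)/CC(OC(C)=O)CC(=C)C[C@H](O)[C@@H](C(=C)CO[Si](CC)(CC)CC)COC(C)=O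
F9 | step 11 | (2S,3S,9Z)-3-(TBSO)-9-[(TBSO)methyl]-10-iodo-5-methylidene-2-[3-(TESO)prop-1-en-2-yl]dec-9-ene-1,7-diyl diacetate (both C7 epimers) | I/C=C(CO[Si](C)(C)C(C)(C)C)/CC(OC(C)=O)CC(=C)C[C@H](O[Si](C)(C)C(C)(C)C)[C@@H](C(=C)CO[Si](CC)(CC)CC)COC(C)=O
A1 | alternative 1 | seven-membered diisopropylsilylene acetal (dioxasilepine) with C15 cis to C6 | CC(=O)OC[C@@H](C(=C)CO[Si](CC)(CC)CC)[C@@H]1O[Si](C(C)C)(C(C)C)OCC(CC2(SCCCS2)CC(=C)CCl)=C1
A2 | alternative 1 | acyclic silicon-tethered diene (C5 vinyl and C4 methylene) | CC(=O)OC[C@@H](C(=C)CO[Si](CC)(CC)CC)[C@@H](C=C)O[Si](C(C)C)(C(C)C)OCC(=C)CC1(SCCCS1)CC(=C)CCl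
A3 | alternative 2 | ten-membered C10 ketone (cyclodec-5-enone) with trans lactone and two silyl ethers | O=C1CCC/C(CO[Si](C)(C)C(C)(C)C)=C/[C@H]2OC(=O)C[C@@H]2[C@@H](O[Si](C)(C)C(C)(C)C)C1
A4 | alternative 2 | 1-vinyl-2-alkenylcyclohexanol with fused lactone (vinyl and alkenyl trans) | C=C[C@@]1(O)[C@H](C(=C)CO[Si](C)(C)C(C)(C)C)[C@H]2OC(=O)C[C@@H]2[C@@H](O[Si](C)(C)C(C)(C)C)C1
A5 | alternative 3 | ten-membered carbocycle with free C8 hydroxyl, C10 methylene and C2 dithiane | C=C1CC2(SCCCS2)C/C(CO[Si](C)(C)C(C)(C)C)=C/[C@@H](O[Si](CC)(CC)CC)[C@H](C(=C)CO[Si](CC)(CC)CC)[C@@H](O)C1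
A6 | alternative 3 | eleven-membered α-stannyl allyl ether | C=C1CO[C@H]([Sn](CCCC)(CCCC)CCCC)[C@@H](C(=C)CO[Si](CC)(CC)CC)[C@H](O[Si](CC)(CC)CC)/C=C(CO[Si](C)(C)C(C)(C)C)/CC2(SCCCS2)C1
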